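Free monomer falls faster in Wednesday's run, with a first-order slope of 0.0982 /min, than in Monday's, at 0.0884 /min. Wednesday's run also held less impurity, at equal initiator.

| flask | free monomer | initiator | impurity | remark | time |
|---|---|---|---|---|---|
| Wednesday's | 0.91 M | 4.5 mM | 1.2 mM | run made earlier |  |
| Monday's | 0.46 M | 4.5 mM | 1.8 mM | run made earlier |  |
| cedar | 0.91 M | 4.5 mM | 1.8 mM |  | 40 min |
| oak | 0.91 M | 10 mM | 1.8 mM |  | 40 min |

| run | time / min | monomer in chains / % | free monomer / % |
|---|---|---|---|
| Wednesday's | 3.00 | 24.0 | 77.0 |
| Wednesday's | 6.00 | 43.2 | 56.6 |
| Wednesday's | 8.00 | 52.3 | 46.9 |
| Wednesday's | 12.0 | 68.3 | 30.8 |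
| Wednesday's | 15.0 | 77.8 | 23.7 |
| Monday's | 1.00 | 3.4 | 94.3 |
| Monday's | 2.00 | 10.6 | 87.6 |
| Monday's | 4.00 | 25.8 | 76.7 |
| Monday's | 8.00 | 45.9 | 56.5 |
| Monday's | 15.0 | 68.5 | 29.0 |

(standard deviation of a reading: 1 percentage point)

- which of the two ends with the longer chains by the average number of monomer units in a chain (chains begun, living or dead) ("neither" if they lie within 10%) (cedar / oak / neither)
- average number of monomer units in a chain (chains begun, living or dead) at the end, cedar
- average number of monomer units in a chain (chains begun, living or dead) at the end, oak

- the average divides the monomer in chains by the number of chains begun, living and dead together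
- the earlier runs do not show the number of chains; that part of a forecast is a guess
- no earlier run changes the charge of initiator; that part of a forecast is a guess

The readings give a ladder of three times. The shortest is the start-up: Monday's monomer in chains reaches 3.4% by 1.00 min, then adds 7.2 percentage points in the next 1.00 min. After it, the flask looks like a fixed stock of growing chains, and free monomer falls in a pseudo-first-order way. The next rung is that fall, with a time of 10.2 min in Wednesday's run. The top rung is the asked 40 min, about 3.92 such times.

The quantity carried here is the surviving initiator 2.70 mM: initiator charged minus impurity charged, taking one initiator lost per impurity and one chain per initiator that remains. For cedar it is the value just printed. It predicts a slope ratio of 1.22 between Wednesday and Monday, and the readings give 1.11. That is the same direction, but the scatter allows no more, and the chain number itself is a guess.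

Scaling Wednesday's slope by surviving initiator gives cedar a slope of 0.0803 /min, and this reckoning then leaves 4.03% of cedar's free monomer at 40 min. Cedar's chains then average 323. Oak, with 8.20 mM, reaches 111, assuming its monomer is consumed.

The forecast also names cedar, but gives 200 for cedar and 93 for oak, saying “I assume nearly all initiator begins chains”. Its figures lie below this reckoning.

The flasks give cedar, with 323 for cedar and 111 for oak.

    free monomer + initiator → living end + monomer in chains (k = 0.0502 /M/s)
    initiator + impurity → spent initiator (k = 143 /M/s)
    free monomer + living end → monomer in chains + living end, rate k3*[living end]*[free monomer] (k = 0.500 /M/s)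

Oak ends at 111 against 323 on cedar's charge of initiator, and that difference in initiator is the main reason for the gap. In cedar, with each partner held at its charge, initiator's half-life is 2.7 s against impurity and 15.2 s against free monomer. With that loss removed, cedar ends at 201 instead of 323, which is a part of the story. Cedar's living end stands at 0.00270 M, matching its surviving initiator of 2.70 mM. The neighbour of oak, charged with 0.0060 M of initiator, has 4.20 mM surviving. Its 99.3% of monomer in chains then reckons to 215, and the flask gives 215.

The earlier runs and the new flask were computed with made-up constants; the scatter is artificial.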